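Start from the leftover: if every J that reacts ends as G, Q or E, then whatever those three readings leave missing from the charge is unreacted J, and you have a J column for each of these runs.

| flask | J | L | remark | time |
|---|---|---|---|---|
| blue | 0.40 M | 2.5 equiv | run made earlier |  |
| grey | 0.20 M | 2.5 equiv | run made earlier |  |
| amber | 0.30 M | 2.5 equiv | run made earlier |  |
| gamma | 0.40 M | 2.50 equiv | a closed flask charged with all of it at once and left for 3.0 h | 3.0 h |
| delta | 0.40 M | 2.50 equiv | a tube with plug flow, the mixed feed as stated, residence time 3.0 h | 3.0 h |
| eta | 0.40 M (fed, over 2.40 h) | 2.50 equiv | a stirred flask in which J is dosed at a steady rate over 2.40 h without added volume, worked up at 3.0 h | 3.0 h |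
| theta | 0.40 M | 2.50 equiv | one stirred flow tank at steady state, fed with the mixture as stated, mean residence time 3.0 h |  |

| run | time / h | G / % | Q / % | E / % |
|---|---|---|---|---|
| blue | 0.250 | 18.6 | 1.4 | 5.2 |
| blue | 0.417 | 24.1 | 1.4 | 9.8 |
| blue | 0.667 | 26.8 | 2.8 | 18.5 |
| blue | 1.00 | 25.8 | 4.3 | 27.0 |
| blue | 2.00 | 21.9 | 5.9 | 45.5 |
| blue | 3.00 | 18.2 | 6.5 | 53.6 |
| grey | 0.417 | 17.3 | 0.4 | 3.7 |
| grey | 0.833 | 24.3 | 0.5 | 8.6 |
| grey | 1.33 | 25.6 | 1.6 | 17.0 |
| grey | 1.50 | 27.0 | 2.1 | 19.7 |
| grey | 2.00 | 26.1 | 3.3 | 25.0 |
| grey | 2.50 | 26.3 | 4.2 | 30.0 |
| amber | 0.167 | 11.4 | 1.1 | 0.9 |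
| amber | 0.500 | 22.6 | 0.2 | 8.0 |
| amber | 0.833 | 25.9 | 2.2 | 17.2 |
| amber | 1.33 | 27.1 | 3.0 | 26.9 |
| amber | 2.00 | 24.4 | 4.9 | 37.2 |
| amber | 2.50 | 23.6 | 4.9 | 41.6 |

(scatter of a reading: 0.5 percentage points)

- the stated concentrations are those of everything mixed, before any reaction; amounts are the same in each set-up
- the feed brings no volume worth counting
- the earlier runs were made in a closed, stirred flask

- the set-up with the highest share of G in all that became G or Q or E, at the outlet or at the end ("none" if the first two lie within 2 percentage points) (gamma / delta / eta / theta / none)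
- share of G in all that became G or Q or E, at the outlet or at the end, gamma
- share of G in all that became G or Q or E, at the outlet or at the end, delta
- share of G in all that became G or Q or E, at the outlet or at the end, eta
- share of G in all that became G or Q or E, at the outlet or at the end, theta

G rises and then sinks in blue and amber and levels off in grey, so at its crest gain and loss balance, and the [J]/[G] read there says how readily G is lost against how readily it is formed. The crest readings give 1.94 in blue at 0.667 h, 1.90 in grey at 1.50 h and 1.59 in amber at 1.33 h, with a mean of 1.81. Call this m, a selectivity factor: by reaction G gains while it stands below the balance level [J]/m and loses above it.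

You should doubt amber's figure, which lies below the other two, and the crest is flat: one reading later, at 1.00 h, blue has lost 1 percentage point of G while its ratio has gone to 1.66, so m as read is uncertain by about 0.274. You should also doubt L, whose equivalents stayed the same in these runs, so m carries over to eta if L enters gain and loss alike.

My own reckoning takes gamma from blue's reading at 3.00 h, the same charge and time. The ratio there is 1.19, under m, so blue's G stands above its balance level, and the share is 23.2%; a plug-flow tube should match it. For eta, blue at 1.00 h shows a share of 45.2% with more J unreacted than at 3.00 h. But J dosed early has had time to go on, so I put eta between those two figures.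

The forecast names eta, with gamma 23%, delta 23%, eta 37% (range 28% to 43%) and theta 26%, reasoning “Dosing: J stays low and conversion is lower”.

The flask gives eta, with gamma 22.8%, delta 22.8%, eta 36.0% and theta 28.7%, so the forecast held.

    J + L → G (k = 1.20 M⁻¹ h⁻¹)
    L + G → Q (k = 0.260 M⁻¹ h⁻¹)
    L + G → E (k = 1.90 M⁻¹ h⁻¹)
    L → X (k = 0.190 h⁻¹)

[L] stands in both G's gain and its loss, so it cancels in their ratio, and at 3.00 h loss over gain, m[G]/[J] with m as read, is 1.63 in gamma against 0.958 in eta. In percent of the J charged, gamma's G of 18.2% stands over its balance level of 11.2%, while eta's 21.5% stands beside 22.4%.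

Read eta at 8.0 h instead: with J at 23.2%, m puts the balance level at 12.8%, below the G present at 3.00 h, so G should have come down from there. Computed, G is 18.3% and the share 23.8%.

Readings and results come from a simulation on assumed constants.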